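- The question was which of the four flasks holds the most X at 20 h, as a fraction of the L charged, and whether amber's cool start pays.

| flask | L | Z | Q | temperature | remark | time |
|---|---|---|---|---|---|---|
| spring | 10 mM | 2 equiv | 1.4 equiv | 98 °C | run made earlier |  |
| summer | 10 mM | 2 equiv | 2.2 equiv | 114 °C | run made earlier |  |
| winter | 10 mM | 1 equiv | 1 equiv | 98 °C | run made earlier |  |
| amber | 10 mM | 2.00 equiv | 1.00 equiv |  | at 90 °C until 4.0 h, from then on at 120 °C | 20 h |
| red | 10 mM | 2.00 equiv | 1.00 equiv | 120 °C |  | 20 h |
| blue | 10 mM | 2.00 equiv | 1.00 equiv | 90 °C |  | 20 h |
| green | 10 mM | 2.00 equiv | 1.00 equiv | 105 °C |  | 20 h |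

- spring (time / h: X / %): 6.00: 4.5; 20.0: 11.6; 40.0: 15.0; 72.0: 17.2
- summer (time / h: X / %): 5.00: 5.6; 10.0: 8.9; 15.0: 11.0; 20.0: 11.9; 25.0: 13.0
- winter (time / h: X / %): 6.00: 4.9; 20.0: 12.3; 40.0: 16.5; 72.0: 18.3

(standard deviation of a reading: 0.3 percentage points)

- as a solid, counted per litre of solution: Q
- at the start none of Q is in solution

- the flask with the highest amount of X, in percent of the L charged ("all alike" if they lie within 1.5 percentage points) (amber / red / blue / green / all alike)
- final X, as a percentage of the L charged, in amber
- final X, as a percentage of the L charged, in red
- final X, as a percentage of the L charged, in blue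
- final X, as a percentage of the L charged, in green

- From spring to winter the charges of Q and Z both went down, yet the last reading rose from 17.2% to 18.3%, so I carried the readings of spring and summer over to amber's charges without a correction.
- For the bound from above I let amber's cool stage run at spring's opening slope, 3.00% by the change, although spring stood warmer, and added summer's whole last reading, 13.0%; together they make the cap, 16.0%, the most X I allowed amber at 20 h.
- For the bound from below I took summer's reading at 15.0 h, 11.0%, close to the 16.0 h amber spends hot, and scaled it by the part of spring's last reading still unmade after the cool stage, which with the cool gain gives 12.1%.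
- That lower bound already stood above the spring and summer readings at 20.0 h, so I expected amber to lead.
- The forecast gave amber 12.5%, red 12%, blue 9.5% and green 12.1%, with “Amber is marginally highest”, which put amber inside my bracket.
- Amber gave 15.5%, against red 11.6%, blue 9.68% and green 12.2%, so amber led. At the change of temperature, at 4.00 h, amber held X 2.11%, less than the 3.00% I had allowed. The result stood 0.50 percentage points under the cap.

    L + E → X (k = 14.8 /M/h, Ea = 93.0 kJ/mol)
    Q ⇌ E, rate k2*(cs2 - [E]) while solid is left; crystals form when [E] > cs2 (solubility = 1.70 mM, k = 0.258 /h)
    2 L → D (k = 10.1 /M/h, Ea = 75.0 kJ/mol)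
    Z + E → G (k = 3.17 /M/h, Ea = 67.0 kJ/mol)
    (constants at 90 °C)

- In these equations the step to X is first order in L and the step to D second order, so for amber's recipe with L at 40 mM I scaled the cap by the ratio of charges and got 4.00%; that flask gave 2.99%, with 0.77% of its L left.

The earlier runs and the new flask are calculated with constants of no real substance; the scatter is artificial.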